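The readings were generated by integration for substances that don't exist; the scatter is artificial.

- The number I carry for this flask is 75.0%, the partner ceiling: c(coupling partner) over the two substrates together, which is the sum of both products the partner can pay for at one partner per product. Below 100 percent, the coupling partner is the limiting reagent.

| flask | left-handed substrate | right-handed substrate | coupling partner | precatalyst | impurity | remark | time |
|---|---|---|---|---|---|---|---|
| east | 0.15 M | 0.15 M | 0.45 M (fed, over 80 s) | 1.5 mM | 0.45 mM | run made earlier |  |
| north-east | 0.60 M | 0.60 M | 0.45 M (fed, over 80 s) | 1.5 mM | 0.45 mM | run made earlier |  |
| south-west | 0.30 M | 0.30 M | 0.45 M (fed, over 80 s) | 3 mM | 0.45 mM | run made earlier |  |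
| flask | 0.30 M | 0.30 M | 0.450 M (fed, over 80 s) | 1.5 mM | 0.45 mM |  | 15 h |

| run | time / h | left-handed product / % |
|---|---|---|
| east | 1.33 | 46.9 |
| east | 3.00 | 50.0 |
| east | 8.00 | 50.2 |
| east | 20.0 | 51.1 |
| north-east | 5.00 | 13.5 |
| north-east | 10.0 | 13.9 |
| north-east | 15.0 | 14.4 |
| north-east | 20.0 | 14.3 |
| south-west | 5.00 | 33.1 |
| south-west | 10.0 | 32.5 |
| south-west | 15.0 | 32.3 |
| south-west | 20.0 | 32.3 |

(scatter of a reading: 0.5 percentage points)

- free catalyst is single-handed; left-handed substrate and right-handed substrate are mirror images of each other, charged as a racemate, each of them at the stated concentration
- what may be going on: free catalyst + left-handed substrate <-> catalyst intermediate A; free catalyst + right-handed substrate <-> catalyst intermediate B; coupling partner + catalyst intermediate A -> free catalyst + left-handed product; coupling partner + catalyst intermediate B -> free catalyst + right-handed product; free catalyst + impurity -> spent catalyst; precatalyst -> free catalyst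
- the reaction counts as stopped when no species that holds the left-handed substrate and right-handed substrate together changes by six tenths of a point or more over the second half of the time

- which holds at 15 h: what has brought the reaction to rest, or that it has not come to rest (the coupling partner has run out first / it is still moving / forward and back rates have come level / no working catalyst is left / all of the left-handed substrate has reacted)
- how much left-handed product there is at 15 h, in percent of the left-handed substrate and right-handed substrate together charged
- amount of left-handed product if the flask were left three thousand times as long, in percent of the left-handed substrate and right-handed substrate together charged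

- Coupling partner: by hand, more partner per substrate lifts the ceiling. The east run, with the flask's partner on less substrate, has a ceiling of 150%, and its left-handed product reads 50.2% at 8.00 h, about what the left-handed substrate's charge allows.
- Precatalyst: by hand, it does not enter the ceiling. The south-west run has twice the flask's precatalyst at the flask's ceiling, 75.0%. The east run, with the flask's precatalyst, reads 50.0% at 3.00 h, which is earlier than the flask's 15 h.
- Impurity: by hand, if each impurity takes one catalyst, the flask keeps 70.0% of its catalyst, since 1.5 mM is more than 0.45 mM.
- Time: by hand, each product needs a partner, so standing at the ceiling adds none. The south-west readings go from 33.1% at 5.00 h to 32.3% at 20.0 h, with a scatter of 0.5 percentage points.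
- My reckoning is short: find a run with the same ceiling and read it. The mean of the south-west readings gives 32.5% of left-handed product, which I expect at 15 h and later alike, with the coupling partner out first.
- The forecast says the coupling partner has run out first, 32.3% and 32.3%, below my mean, on the grounds “Partner is gone, so the product stays at about 32.3%”.
- The flask gives the coupling partner has run out first, 32.1% and 32.1%.

    free catalyst + left-handed substrate ⇌ catalyst intermediate A (K = 4.50 /M, k = 210 /M/s)
    free catalyst + right-handed substrate ⇌ catalyst intermediate B (K = 18.0 /M, k = 230 /M/s)
    coupling partner + catalyst intermediate A → free catalyst + left-handed product (k = 0.980 /M/s)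
    coupling partner + catalyst intermediate B → free catalyst + right-handed product (k = 0.470 /M/s)
    free catalyst + impurity → spent catalyst (k = 140 /M/s)
    precatalyst → free catalyst (k = 0.0110 /s)

- At 15 h the flask holds 32.1% of left-handed product and 42.9% of right-handed product, together 75.0% against the ceiling of 75.0%, with 0% of the coupling partner left, and half of the right-handed coupling is done by 0.358 h, far earlier than 15 h. The neighbour charged with 1.8 M of coupling partner has a ceiling of 300%, and it ends with 50.0% of left-handed product and 50.0% of right-handed product.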